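**Retrosynthetic overview**
1. The target is reached by hydrogenolysis of nine benzyl ethers from bis-gallate 16. Both gallates are put on the 3,7-diol 14 in one Steglich acylation. O7 is kept apart from O5 from the first step as a tosylate; O5, O3' and O4' are benzyl ethers.
2. The C3–O bond comes from a C3–CHO group by Baeyer–Villiger oxidation with retention, so the ring C precursor is the trans-2-arylchroman-3-carbaldehyde 11. The formyl carbon is a temporary activating group.
3. Rings A and B and both galloyl rings are bought. Ring C is the only ring formed, closed through the C2–C3 bond in an amine-catalysed internal redox cascade of cinnamaldehyde 7: a [1,5]-hydride shift from C2–H to C4, then closure of the enamine carbon C3 onto the oxocarbenium carbon C2, which sets both stereocentres.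
4. Enabling feature: the hydrogen on C2 is α to the ring oxygen O1 and benzylic to the para-oxygenated ring B, so C2 is a hydride donor and latent oxocarbenium carbon. It sits 1,5 to C4, which is a methylene in the target and can take up that hydride, leaving C3 as the nucleophilic α-carbon of an aldehyde.
5. Enal 7 comes from 2,4,6-trihydroxybenzaldehyde by 4-O-tosylation, two Williamson etherifications and a Wittig two-carbon homologation.

Key step: step 5

Remark: compounds 3, 6 and 15 and both enantiomers of the pyrrolidine catalyst are taken as catalogue materials.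
Remark: the sense of induction in step 5 is assigned from the usual shielding model of diarylprolinol silyl ether enamines (attack anti to the diarylmethyl group) with a diequatorial chair-like closure. This calls for the (R)-catalyst; the (S)-catalyst is the alternative should the sense prove opposite.

Step 1
Reactants: 1 2,4,6-trihydroxybenzaldehyde
Product: 2 4-formyl-3,5-dihydroxyphenyl 4-methylbenzenesulfonate
Conditions: TsCl (1.0 equiv), K2CO3 (1.0 equiv), acetone, 0 °C to rt
Reagents that add atoms: 4-toluenesulfonyl chloride (TsCl), Cc1ccc(cc1)S(Cl)(=O)=O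
Why: Selective O-sulfonylation of the most acidic, non-chelated 4-OH (the two ortho OH groups are hydrogen-bonded to the formyl oxygen) should give the 4-tosylate, which marks the later O7, withstands all later steps and lowers the donor strength of ring A for step 5.

Step 2
Reactants: 2 4-formyl-3,5-dihydroxyphenyl 4-methylbenzenesulfonate; 3 3,4-bis(benzyloxy)benzyl chloride
Product: 4 3-{[3,4-bis(benzyloxy)phenyl]methoxy}-4-formyl-5-hydroxyphenyl 4-methylbenzenesulfonate
Conditions: 3 (1.0 equiv), K2CO3 (1.05 equiv), NaI (10 mol %), DMF, rt to 40 °C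
Reagents that add atoms: none
Why: Williamson etherification of one of the two equivalent ortho phenols should stop at the monoether, because the remaining OH is then held in a strong hydrogen bond to the formyl oxygen and only one equivalent of 3 is used.

Step 3
Reactants: 4 3-{[3,4-bis(benzyloxy)phenyl]methoxy}-4-formyl-5-hydroxyphenyl 4-methylbenzenesulfonate
Product: 5 3-(benzyloxy)-5-{[3,4-bis(benzyloxy)phenyl]methoxy}-4-formylphenyl 4-methylbenzenesulfonate
Conditions: BnBr (1.5 equiv), K2CO3, DMF, 60 °C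
Reagents that add atoms: benzyl bromide (BnBr), BrCc1ccccc1
Why: Williamson etherification of the chelated phenol is forced with excess benzyl bromide at higher temperature, conditions the aryl tosylate and the other ethers should tolerate.

Step 4
Reactants: 5 3-(benzyloxy)-5-{[3,4-bis(benzyloxy)phenyl]methoxy}-4-formylphenyl 4-methylbenzenesulfonate; 6 (triphenylphosphoranylidene)acetaldehyde
Product: 7 3-(benzyloxy)-5-{[3,4-bis(benzyloxy)phenyl]methoxy}-4-[(E)-3-oxoprop-1-en-1-yl]phenyl 4-methylbenzenesulfonate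
Conditions: 6 (1.3 equiv), toluene, 90 °C
Reagents that add atoms: none
Why: Wittig olefination with the stabilised formylmethylene ylide should give the (E)-cinnamaldehyde, the tosylate para to the formyl group making the hindered aldehyde more electrophilic.

Step 5
Reactants: 7 3-(benzyloxy)-5-{[3,4-bis(benzyloxy)phenyl]methoxy}-4-[(E)-3-oxoprop-1-en-1-yl]phenyl 4-methylbenzenesulfonate
Product: 11 (2S,3S)-5-(benzyloxy)-2-[3,4-bis(benzyloxy)phenyl]-3-formyl-3,4-dihydro-2H-chromen-7-yl 4-methylbenzenesulfonate (2,3-trans), via iminium ion 8 (not isolated), via enamine oxocarbenium ion 9 (not isolated), via cyclised iminium ion 10 (not isolated)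
Conditions: (R)-2-{bis[3,5-bis(trifluoromethyl)phenyl][(trimethylsilyl)oxy]methyl}pyrrolidine (20 mol %), 2,4-dinitrobenzenesulfonic acid (20 mol %, as the preformed 1:1 ammonium salt), H2O (2 equiv), ClCH2CH2Cl, 40 °C; cold aq. NaHCO3 work-up
Reagents that add atoms: none
Why: Proposed new method: condensation of enal 7 with the pyrrolidine gives iminium ion 8, whose C4 accepts hydride from the C2–H bond (α to O1, benzylic to the para-benzyloxy ring B) through a six-membered [1,5] transition state to give enamine oxocarbenium ion 9, and C3 of the enamine then adds to C2 of the oxocarbenium in a Mannich-type closure to iminium ion 10, which hydrolyses to 11 and frees the catalyst. The closest known reaction types are the amine-catalysed enantioselective [1,5]-hydride transfer/ring closure of ortho-(dialkylamino)cinnamaldehydes to tetrahydroquinoline-3-carbaldehydes and the Sc(OTf)3-catalysed hydride shift/cyclisation of 2-(benzyloxy)benzylidene malonates to 2-arylchromans; what is new is the union of iminium activation with an aryl benzyl ether as hydride donor. Ring C closes in a 6-(enolexo)-endo-trig mode. C3 is set by the catalyst, whose diaryl(silyloxy)methyl group shields one face of the (E)-enamine, and C2 is set relative to C3 in a chair-like transition state that places ring B pseudo-equatorial on the (E)-oxocarbenium, so that the 2,3-trans aldehyde should result; C3, being α to the formyl group, can also equilibrate to trans, whereas C2 cannot. The step needs the hydride to come from C2–H and not from the methylene of the 5-benzyloxy group, which is also ortho to the acceptor; the para-benzyloxy group of ring B, which stabilises the oxocarbenium as a quinoid cation, should secure this, while the 7-tosyloxy group and the twist forced by the two ortho substituents keep ring A from quenching the hydride affinity of the iminium ion.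

Step 6
Reactants: 11 (2S,3S)-5-(benzyloxy)-2-[3,4-bis(benzyloxy)phenyl]-3-formyl-3,4-dihydro-2H-chromen-7-yl 4-methylbenzenesulfonate
Product: 13 (2R,3S)-5-(benzyloxy)-2-[3,4-bis(benzyloxy)phenyl]-3-hydroxy-3,4-dihydro-2H-chromen-7-yl 4-methylbenzenesulfonate, via formate 12 (not isolated)
Conditions: mCPBA (1.5 equiv), CH2Cl2, 0 °C to rt; then K2CO3 (cat.), MeOH, 0 °C
Reagents that add atoms: 3-chloroperoxybenzoic acid (mCPBA), OOC(=O)c1cccc(Cl)c1
Why: Baeyer–Villiger oxidation of the α-branched aldehyde should move the secondary C3 to oxygen with retention of configuration to give formate 12, and mild methanolysis then frees the C3 alcohol with the catechin (2R,3S) configuration without touching the aryl tosylate.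

Step 7
Reactants: 13 (2R,3S)-5-(benzyloxy)-2-[3,4-bis(benzyloxy)phenyl]-3-hydroxy-3,4-dihydro-2H-chromen-7-yl 4-methylbenzenesulfonate
Product: 14 (2R,3S)-5-(benzyloxy)-2-[3,4-bis(benzyloxy)phenyl]-3,4-dihydro-2H-chromene-3,7-diol
Conditions: KOH (5 equiv), 1,4-dioxane/H2O, 80 °C; then aq. HCl to pH 5
Reagents that add atoms: none
Why: Hydrolytic cleavage of the aryl sulfonate by attack of hydroxide at sulfur should free the C7 phenol, while the benzyl ethers and both stereocentres are inert because the benzylated 4'-oxygen cannot open ring C through a quinone methide.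

Step 8
Reactants: 14 (2R,3S)-5-(benzyloxy)-2-[3,4-bis(benzyloxy)phenyl]-3,4-dihydro-2H-chromene-3,7-diol; 15 3,4,5-tris(benzyloxy)benzoic acid
Product: 16 (2R,3S)-5-(benzyloxy)-2-[3,4-bis(benzyloxy)phenyl]-3,4-dihydro-2H-chromene-3,7-diyl bis[3,4,5-tris(benzyloxy)benzoate]
Conditions: 15 (2.6 equiv), DCC (3 equiv), 4-(dimethylamino)pyridine (0.3 equiv), CH2Cl2, 0 °C to rt
Reagents that add atoms: none
Why: Steglich esterification should acylate both the C7 phenol and the secondary C3 alcohol in one operation without touching either stereocentre.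

Step 9
Reactants: 16 (2R,3S)-5-(benzyloxy)-2-[3,4-bis(benzyloxy)phenyl]-3,4-dihydro-2H-chromene-3,7-diyl bis[3,4,5-tris(benzyloxy)benzoate]
Product: 17 (2R,3S)-2-(3,4-dihydroxyphenyl)-5-hydroxy-3,4-dihydro-2H-chromene-3,7-diyl bis(3,4,5-trihydroxybenzoate)
Conditions: H2 (1 atm), Pd(OH)2/C, THF/MeOH, rt
Reagents that add atoms: none
Why: Catalytic hydrogenolysis under neutral conditions should remove all nine O-benzyl groups while leaving the alkyl and aryl gallate esters and the cyclic benzylic C2–O1 bond intact.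

**Compound list**
1 | 2,4,6-trihydroxybenzaldehyde | O=Cc1c(O)cc(O)cc1O | starting material
2 | 4-formyl-3,5-dihydroxyphenyl 4-methylbenzenesulfonate | O=Cc1c(O)cc(OS(=O)(=O)c2ccc(C)cc2)cc1O | intermediate
3 | 3,4-bis(benzyloxy)benzyl chloride | ClCc1ccc(OCc2ccccc2)c(OCc2ccccc2)c1 | starting material
4 | 3-{[3,4-bis(benzyloxy)phenyl]methoxy}-4-formyl-5-hydroxyphenyl 4-methylbenzenesulfonate | O=Cc1c(O)cc(OS(=O)(=O)c2ccc(C)cc2)cc1OCc1ccc(OCc2ccccc2)c(OCc2ccccc2)c1 | intermediate
5 | 3-(benzyloxy)-5-{[3,4-bis(benzyloxy)phenyl]methoxy}-4-formylphenyl 4-methylbenzenesulfonate | O=Cc1c(OCc2ccccc2)cc(OS(=O)(=O)c2ccc(C)cc2)cc1OCc1ccc(OCc2ccccc2)c(OCc2ccccc2)c1 | intermediate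
6 | (triphenylphosphoranylidene)acetaldehyde | O=CC=P(c1ccccc1)(c1ccccc1)c1ccccc1 | starting material
7 | 3-(benzyloxy)-5-{[3,4-bis(benzyloxy)phenyl]methoxy}-4-[(E)-3-oxoprop-1-en-1-yl]phenyl 4-methylbenzenesulfonate | O=C/C=C/c1c(OCc2ccccc2)cc(OS(=O)(=O)c2ccc(C)cc2)cc1OCc1ccc(OCc2ccccc2)c(OCc2ccccc2)c1 | intermediate
8 | iminium ion of enal 7 and the (R)-pyrrolidine catalyst (cation) | C1C[C@@H]([N+](C1)=C/C=C/c1c(OCc2ccccc2)cc(OS(=O)(=O)c2ccc(C)cc2)cc1OCc1ccc(OCc2ccccc2)c(OCc2ccccc2)c1)C(O[Si](C)(C)C)(c1cc(C(F)(F)F)cc(C(F)(F)F)c1)c1cc(C(F)(F)F)cc(C(F)(F)F)c1 | intermediate (not isolated)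
9 | (E)-enamine carrying the aryl oxocarbenium ion formed by the [1,5]-hydride shift (cation) | C1C[C@@H](N(C1)/C=C/Cc1c(OCc2ccccc2)cc(OS(=O)(=O)c2ccc(C)cc2)cc1[O+]=Cc1ccc(OCc2ccccc2)c(OCc2ccccc2)c1)C(O[Si](C)(C)C)(c1cc(C(F)(F)F)cc(C(F)(F)F)c1)c1cc(C(F)(F)F)cc(C(F)(F)F)c1 | intermediate (not isolated)
10 | iminium ion of the ring-closed trans-chroman-3-carbaldehyde (cation) | C1C[C@@H]([N+](C1)=C[C@H]1Cc2c(OCc3ccccc3)cc(OS(=O)(=O)c3ccc(C)cc3)cc2O[C@@H]1c1ccc(OCc2ccccc2)c(OCc2ccccc2)c1)C(O[Si](C)(C)C)(c1cc(C(F)(F)F)cc(C(F)(F)F)c1)c1cc(C(F)(F)F)cc(C(F)(F)F)c1 | intermediate (not isolated)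
11 | (2S,3S)-5-(benzyloxy)-2-[3,4-bis(benzyloxy)phenyl]-3-formyl-3,4-dihydro-2H-chromen-7-yl 4-methylbenzenesulfonate | O=C[C@H]1Cc2c(OCc3ccccc3)cc(OS(=O)(=O)c3ccc(C)cc3)cc2O[C@@H]1c1ccc(OCc2ccccc2)c(OCc2ccccc2)c1 | intermediate
12 | (2R,3S)-5-(benzyloxy)-2-[3,4-bis(benzyloxy)phenyl]-3-(formyloxy)-3,4-dihydro-2H-chromen-7-yl 4-methylbenzenesulfonate | O=CO[C@H]1Cc2c(OCc3ccccc3)cc(OS(=O)(=O)c3ccc(C)cc3)cc2O[C@@H]1c1ccc(OCc2ccccc2)c(OCc2ccccc2)c1 | intermediate (not isolated)
13 | (2R,3S)-5-(benzyloxy)-2-[3,4-bis(benzyloxy)phenyl]-3-hydroxy-3,4-dihydro-2H-chromen-7-yl 4-methylbenzenesulfonate | O[C@H]1Cc2c(OCc3ccccc3)cc(OS(=O)(=O)c3ccc(C)cc3)cc2O[C@@H]1c1ccc(OCc2ccccc2)c(OCc2ccccc2)c1 | intermediate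
14 | (2R,3S)-5-(benzyloxy)-2-[3,4-bis(benzyloxy)phenyl]-3,4-dihydro-2H-chromene-3,7-diol | O[C@H]1Cc2c(OCc3ccccc3)cc(O)cc2O[C@@H]1c1ccc(OCc2ccccc2)c(OCc2ccccc2)c1 | intermediate
15 | 3,4,5-tris(benzyloxy)benzoic acid | OC(=O)c1cc(OCc2ccccc2)c(OCc2ccccc2)c(OCc2ccccc2)c1 | starting material
16 | (2R,3S)-5-(benzyloxy)-2-[3,4-bis(benzyloxy)phenyl]-3,4-dihydro-2H-chromene-3,7-diyl bis[3,4,5-tris(benzyloxy)benzoate] | O=C(O[C@H]1Cc2c(OCc3ccccc3)cc(OC(=O)c3cc(OCc4ccccc4)c(OCc4ccccc4)c(OCc4ccccc4)c3)cc2O[C@@H]1c1ccc(OCc2ccccc2)c(OCc2ccccc2)c1)c1cc(OCc2ccccc2)c(OCc2ccccc2)c(OCc2ccccc2)c1 | intermediate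
17 | (2R,3S)-2-(3,4-dihydroxyphenyl)-5-hydroxy-3,4-dihydro-2H-chromene-3,7-diyl bis(3,4,5-trihydroxybenzoate) | O=C(Oc1cc(O)c2c(c1)O[C@H](c1ccc(O)c(O)c1)[C@@H](OC(=O)c1cc(O)c(O)c(O)c1)C2)c1cc(O)c(O)c(O)c1 | target

**Step count and risks**
Total step count: 9. Longest linear sequence: 9 steps (from 1 to 17).

Steps most likely to fail:

Step 5. The hydride shift may not occur because the iminium ion of so electron-rich an enal has too little hydride affinity. The hydride may instead come from the methylene of the 5-benzyloxy group. The acid co-catalyst may ionise the acid-labile 3,4-bis(benzyloxy)benzyl ether. The enamine of the product may open ring C by loss of the aryloxide from C2 and so erode the enantiomeric purity. The fallback uses known chemistry, sets out from aldehyde 5 and comes back at aldehyde 11. Knoevenagel condensation of 5 with dimethyl malonate (TiCl4, pyridine, THF, 0 °C to rt) should give dimethyl arylidenemalonate F1, a doubly activated and stronger hydride acceptor. Sc(OTf)3 (10 mol %) in ClCH2CH2Cl at reflux should then effect the Lewis-acid form of the same [1,5]-hydride shift and C2–C3 closure, a reaction type established for 2-(benzyloxy)benzylidene malonates, to give racemic chroman-3,3-diester F2. Krapcho demethoxycarbonylation (LiCl, wet DMSO, 140 °C), followed by equilibration with DBU, should give racemic trans methyl ester F3. Its enantiomers are separated by preparative chromatography on a chiral stationary phase to give (2S,3S)-methyl ester F4. Reduction of F4 with DIBAL-H (toluene, −78 °C) gives aldehyde 11.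

Step 6. The formyl hydrogen may migrate instead of C3, so that over-oxidation to the carboxylic acid replaces formate formation, and the peracid may attack the electron-rich rings on long exposure. The fallback sets out from aldehyde 11 and comes back at alcohol 13. Addition of MeMgBr (THF, −78 °C) should give methyl carbinol F5 as a mixture of epimers at the new carbinol carbon. Dess–Martin periodinane (CH2Cl2, NaHCO3) gives methyl ketone F6, which keeps or regains the 2,3-trans arrangement. Baeyer–Villiger oxidation (mCPBA, NaHCO3, CH2Cl2), in which the secondary C3 migrates in preference to methyl with retention, gives acetate F7. Methanolysis (K2CO3, MeOH) gives 13.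

Step 4. Olefination of the di-ortho-substituted, electron-rich aldehyde with the stabilised ylide may be sluggish, and the enal formed may react again to give the dienal. The fallback sets out from aldehyde 5 and comes back at enal 7. Horner–Wadsworth–Emmons reaction with triethyl phosphonoacetate (NaH, THF) should give ethyl (E)-cinnamate F8. DIBAL-H (CH2Cl2, −78 °C) gives (E)-allylic alcohol F9. MnO2 (CH2Cl2, rt) oxidises F9 to 7.

**Further compounds**
F1 | step 5 | dimethyl 2-{[2-(benzyloxy)-6-{[3,4-bis(benzyloxy)phenyl]methoxy}-4-(tosyloxy)phenyl]methylidene}propanedioate | COC(=O)C(=Cc1c(OCc2ccccc2)cc(OS(=O)(=O)c2ccc(C)cc2)cc1OCc1ccc(OCc2ccccc2)c(OCc2ccccc2)c1)C(=O)OC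
F2 | step 5 | dimethyl 5-(benzyloxy)-2-[3,4-bis(benzyloxy)phenyl]-7-(tosyloxy)-2H-chromene-3,3(4H)-dicarboxylate, racemic | COC(=O)C1(C(=O)OC)Cc2c(OCc3ccccc3)cc(OS(=O)(=O)c3ccc(C)cc3)cc2OC1c1ccc(OCc2ccccc2)c(OCc2ccccc2)c1
F3 | step 5 | methyl trans-5-(benzyloxy)-2-[3,4-bis(benzyloxy)phenyl]-7-(tosyloxy)-3,4-dihydro-2H-chromene-3-carboxylate, racemic (both enantiomers written) | COC(=O)[C@H]1Cc2c(OCc3ccccc3)cc(OS(=O)(=O)c3ccc(C)cc3)cc2O[C@@H]1c1ccc(OCc2ccccc2)c(OCc2ccccc2)c1.COC(=O)[C@@H]1Cc2c(OCc3ccccc3)cc(OS(=O)(=O)c3ccc(C)cc3)cc2O[C@H]1c1ccc(OCc2ccccc2)c(OCc2ccccc2)c1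
F4 | step 5 | methyl (2S,3S)-5-(benzyloxy)-2-[3,4-bis(benzyloxy)phenyl]-7-(tosyloxy)-3,4-dihydro-2H-chromene-3-carboxylate | COC(=O)[C@H]1Cc2c(OCc3ccccc3)cc(OS(=O)(=O)c3ccc(C)cc3)cc2O[C@@H]1c1ccc(OCc2ccccc2)c(OCc2ccccc2)c1
F5 | step 6 | 5-(benzyloxy)-2-[3,4-bis(benzyloxy)phenyl]-3-(1-hydroxyethyl)-3,4-dihydro-2H-chromen-7-yl 4-methylbenzenesulfonate, ring stereocentres as in 11 (2,3-trans), mixture of epimers at the carbinol carbon | CC(O)[C@H]1Cc2c(OCc3ccccc3)cc(OS(=O)(=O)c3ccc(C)cc3)cc2O[C@@H]1c1ccc(OCc2ccccc2)c(OCc2ccccc2)c1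
F6 | step 6 | (2S,3S)-3-acetyl-5-(benzyloxy)-2-[3,4-bis(benzyloxy)phenyl]-3,4-dihydro-2H-chromen-7-yl 4-methylbenzenesulfonate | CC(=O)[C@H]1Cc2c(OCc3ccccc3)cc(OS(=O)(=O)c3ccc(C)cc3)cc2O[C@@H]1c1ccc(OCc2ccccc2)c(OCc2ccccc2)c1
F7 | step 6 | (2R,3S)-3-(acetyloxy)-5-(benzyloxy)-2-[3,4-bis(benzyloxy)phenyl]-3,4-dihydro-2H-chromen-7-yl 4-methylbenzenesulfonate | CC(=O)O[C@H]1Cc2c(OCc3ccccc3)cc(OS(=O)(=O)c3ccc(C)cc3)cc2O[C@@H]1c1ccc(OCc2ccccc2)c(OCc2ccccc2)c1
F8 | step 4 | ethyl (E)-3-[2-(benzyloxy)-6-{[3,4-bis(benzyloxy)phenyl]methoxy}-4-(tosyloxy)phenyl]prop-2-enoate | CCOC(=O)/C=C/c1c(OCc2ccccc2)cc(OS(=O)(=O)c2ccc(C)cc2)cc1OCc1ccc(OCc2ccccc2)c(OCc2ccccc2)c1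
F9 | step 4 | 3-(benzyloxy)-5-{[3,4-bis(benzyloxy)phenyl]methoxy}-4-[(E)-3-hydroxyprop-1-en-1-yl]phenyl 4-methylbenzenesulfonate | OC/C=C/c1c(OCc2ccccc2)cc(OS(=O)(=O)c2ccc(C)cc2)cc1OCc1ccc(OCc2ccccc2)c(OCc2ccccc2)c1
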